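## Retrosynthetic overview

- **Numbering (germacrane):** C1 furanone C=O, C2 furanone =CH, C3 furanone O–C=, C4 CHMe, C5 CHOH, C6 lactone CH–O, C7 lactone CH, C8 CH–O‑isovalerate, C9 CHOH, C10 C(Me)–O.
- **Enabling feature:** in the 3(2H)-furanone ring, ring‑O–C3=C2 is the O,C‑enolate of a methyl ketone. C1(=O)–C10(Me)(O) together with the free hydroxyl on the neighbouring C9 is an opened 2,3‑epoxy (glycidic) acyl group. A C2/O bis‑nucleophile therefore meets a C1/C10 bis‑electrophile.
- **Key disconnection:** C2–C1 and O–C10 are cut together. This opens the ten‑membered carbocycle and the furanone to a monocyclic methyl ketone that carries a glycidic pentafluorophenyl ester.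
- **Precursor assembly:**
  - epoxide by Sharpless epoxidation of an E‑allylic alcohol, and methyl ketone by Wacker oxidation of a vinyl group;
  - α‑methylene lactone from a 1‑bromovinyl diol and CO;
  - C8 by 1,3‑anti reduction of an enone (Weinreb amide plus alkenyl Grignard reagent);
  - C6/C7 by an Evans syn aldol, and C4/C5 by crotylboration.
- **Ring order:** butyrolactone (step 12), temporary oxirane (step 16), then ten‑membered carbocycle and furanone in one operation (step 19).

Key step: step 19

Remark: the tartrate crotylboronate of step 1 is treated as a stock reagent, made by the standard procedure from trans‑2‑butene, triisopropyl borate and L‑(+)‑diisopropyl tartrate. Stereodescriptors of advanced intermediates refer to the germacrane numbering above.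

## Route

Step 1
Reactants: 1 (R)-2,2-dimethyl-1,3-dioxolane-4-carbaldehyde
Product: 2 (1S,2S)-1-[(4R)-2,2-dimethyl-1,3-dioxolan-4-yl]-2-methylbut-3-en-1-ol
Conditions: (R,R)-diisopropyl tartrate (E)-crotylboronate, 4 Å MS, toluene, −78 °C; then H2O
Reagents that add atoms: (R,R)-diisopropyl tartrate (E)-crotylboronate CC(C)OC(=O)[C@@H]1OB(C/C=C/C)O[C@H]1C(=O)OC(C)C
Why: Roush asymmetric crotylboration through a closed chair transition state: the E‑crotyl geometry gives the anti C4‑methyl/C5‑hydroxyl pair, and the Si‑face preference of the (R,R)-tartrate reagent is matched with the Felkin–Anh/Cornforth preference of 1, so both new stereocentres are set by reagent and substrate acting in the same sense.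

Step 2
Reactants: 2 (1S,2S)-1-[(4R)-2,2-dimethyl-1,3-dioxolan-4-yl]-2-methylbut-3-en-1-ol
Product: 3 tert-butyldimethylsilyl ether of 2
Conditions: TBSOTf, 2,6-lutidine, CH2Cl2, 0 °C
Reagents that add atoms: tert-butyldimethylsilyl triflate CC(C)(C)[Si](C)(C)OS(=O)(=O)C(F)(F)F
Why: Silyl triflate silylation of a hindered secondary alcohol with a non‑nucleophilic base, which touches no stereocentre and gives a C5 ether that is a poor leaving group in the later enolate chemistry.

Step 3
Reactants: 3 tert-butyldimethylsilyl ether of 2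
Product: 5 (2S,3S)-2-(tert-butyldimethylsilyloxy)-3-methylpent-4-enal, via terminal diol 4 (not isolated)
Conditions: H5IO6, EtOAc, 23 °C
Reagents that add atoms: none
Why: Periodic acid first hydrolyses the terminal acetonide and then cleaves the 1,2‑diol (Malaprade glycol cleavage), the secondary silyl ether and the alkene are inert, and the base‑free medium keeps the α‑silyloxy aldehyde centre C5 intact.

Step 4
Reactants: 6 3-bromobut-3-en-1-ol
Product: 8 3-bromobut-3-enoic acid, via 3-bromobut-3-enal 7 (not isolated)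
Conditions: TEMPO (cat.), PhI(OAc)2, MeCN/H2O, 0→23 °C
Reagents that add atoms: water O
Why: Oxoammonium (TEMPO) oxidation of a primary alcohol through the aldehyde hydrate to the acid, mild enough to leave the vinyl bromide and the β,γ‑position of the double bond unchanged.

Step 5
Reactants: 8 3-bromobut-3-enoic acid; 9 (S)-4-benzyloxazolidin-2-one
Product: 11 (S)-4-benzyl-3-(3-bromobut-3-enoyl)oxazolidin-2-one, via mixed pivalic anhydride 10 (not isolated)
Conditions: PivCl, Et3N, THF, −20 °C; then LiCl, 9, −20→23 °C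
Reagents that add atoms: pivaloyl chloride CC(C)(C)C(=O)Cl (its atoms appear only in 10)
Why: N‑Acylation of the Evans auxiliary by the mixed‑anhydride/LiCl method, which needs only a tertiary amine and attacks the less hindered carbonyl of 10.

Step 6
Reactants: 11 (S)-4-benzyl-3-(3-bromobut-3-enoyl)oxazolidin-2-one; 5 (2S,3S)-2-(tert-butyldimethylsilyloxy)-3-methylpent-4-enal
Product: 13 (S)-4-benzyl-3-[(2S,3S,4S,5S)-2-(1-bromoethenyl)-4-(tert-butyldimethylsilyloxy)-3-hydroxy-5-methylhept-6-enoyl]oxazolidin-2-one, via boron dienolate 12 (not isolated)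
Conditions: n-Bu2BOTf, Et3N, CH2Cl2, −78→0 °C; 5, −78→0 °C; H2O2, MeOH, pH 7 buffer
Reagents that add atoms: dibutylboron triflate CCCCB(CCCC)OS(=O)(=O)C(F)(F)F (its atoms appear only in 12)
Why: Evans syn aldol addition: the Z(O)-boron dienolate reacts at its α‑carbon through a Zimmerman–Traxler chair, the benzyl group of the auxiliary fixes the enolate face and thereby C7 and C6 (6,7‑syn), and this strong reagent control overrides the opposite, weaker Cornforth preference of the α‑silyloxy aldehyde.

Step 7
Reactants: 13 Evans aldol adduct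
Product: 14 (2S,3S,4S,5S)-2-(1-bromoethenyl)-4-(tert-butyldimethylsilyloxy)-3-hydroxy-N-methoxy-N,5-dimethylhept-6-enamide
Conditions: MeONHMe·HCl, AlMe3, THF, −20→0 °C; Rochelle salt
Reagents that add atoms: N,O-dimethylhydroxylamine hydrochloride CNOC.Cl
Why: Weinreb transamidation with the aluminium amide, directed to the exocyclic imide carbonyl by the aluminium alkoxide of the free C6 hydroxyl, without change at C7.

Step 8
Reactants: 15 prop-2-yn-1-ol
Product: 17 (E)-3-iodo-2-methylprop-2-en-1-ol, via alkenylalane 16 (not isolated)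
Conditions: AlMe3, Cp2ZrCl2 (cat.), CH2Cl2, 0→23 °C; I2, THF, −30 °C
Reagents that add atoms: trimethylaluminium C[Al](C)C; iodine II
Why: Negishi zirconium‑catalysed syn‑carboalumination places methyl on the internal and aluminium on the terminal alkyne carbon, and iodinolysis with retention gives only the E‑iodide.

Step 9
Reactants: 17 (E)-3-iodo-2-methylprop-2-en-1-ol
Product: 18 (E)-tert-butyl[(3-iodo-2-methylprop-2-en-1-yl)oxy]dimethylsilane
Conditions: TBSCl, imidazole, CH2Cl2, 23 °C
Reagents that add atoms: tert-butyldimethylsilyl chloride CC(C)(C)[Si](C)(C)Cl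
Why: Standard imidazole‑promoted silylation of a primary alcohol.

Step 10
Reactants: 18 (E)-alkenyl iodide; 14 Weinreb amide
Product: 20 (2E,5S,6S,7S,8S)-5-(1-bromoethenyl)-1,7-bis(tert-butyldimethylsilyloxy)-6-hydroxy-2,8-dimethyldeca-2,9-dien-4-one, via alkenylmagnesium chloride 19 (not isolated)
Conditions: 18, i-PrMgCl·LiCl, THF, 0→23 °C; 14 pre‑treated with i-PrMgCl (1 equiv), THF, −20 °C; combine, −20→0 °C; aq. NH4Cl
Reagents that add atoms: isopropylmagnesium chloride–lithium chloride CC(C)[Mg]Cl.[Li+].[Cl-] (its atoms appear only in 19)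
Why: Iodine–magnesium exchange with the turbo‑Grignard reagent retains the E‑geometry and the Weinreb ketone synthesis stops at the chelated tetrahedral intermediate, while the magnesium reagent, unlike a lithium reagent, does not exchange with the vinyl bromide and prior deprotonation of the hydroxyl avoids waste of 19.

Step 11
Reactants: 20 β-hydroxy enone
Product: 21 (2E,4R,5R,6S,7S,8S)-5-(1-bromoethenyl)-1,7-bis(tert-butyldimethylsilyloxy)-2,8-dimethyldeca-2,9-diene-4,6-diol
Conditions: Me4NBH(OAc)3, MeCN/AcOH, −35 °C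
Reagents that add atoms: none
Why: Evans–Saksena reduction: the C6 hydroxyl exchanges an acetate on boron and delivers hydride intramolecularly through a chair transition state, which sets C8 1,3‑anti to C6 and gives 1,2‑reduction only.

Step 12
Reactants: 21 1,3-anti diol
Product: 22 (4R,5S)-5-[(1S,2S)-1-(tert-butyldimethylsilyloxy)-2-methylbut-3-en-1-yl]-4-[(1R,2E)-4-(tert-butyldimethylsilyloxy)-1-hydroxy-3-methylbut-2-en-1-yl]-3-methylideneoxolan-2-one
Conditions: Pd(PPh3)4 (cat.), CO (3 atm), Et3N, THF, 60 °C
Reagents that add atoms: carbon monoxide [C-]#[O+]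
Why: Palladium‑catalysed carbonylative lactonisation of a 2‑bromoalkene bearing a homoallylic hydroxyl (oxidative addition, CO insertion, acyl capture), in which the C6 hydroxyl is used because it leads through a diequatorial palladacycle to the trans‑β,γ‑disubstituted lactone whereas the C8 hydroxyl would give the cis isomer, and no stereocentre is changed.

Step 13
Reactants: 22 hydroxy α-methylene lactone
Product: 23 C8 3-methylbutanoate (isovalerate) of 22
Conditions: isovaleric anhydride, DMAP (cat.), Et3N, CH2Cl2, 0→23 °C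
Reagents that add atoms: isovaleric anhydride CC(C)CC(=O)OC(=O)CC(C)C
Why: DMAP‑catalysed acylation of the single free (allylic, secondary) hydroxyl with retention at C8.

Step 14
Reactants: 23 C8 isovalerate
Product: 24 methyl ketone (4R,5S,6S,7R,8R) in which the vinyl group of 23 has become the C3 acetyl group
Conditions: PdCl2 (cat.), CuCl, O2 (1 atm), DMF/H2O 7:1, 23 °C
Reagents that add atoms: water O
Why: Tsuji–Wacker oxidation: only the monosubstituted alkene coordinates to Pd(II) and takes up water in the Markovnikov sense, the electron‑poor α‑methylene lactone and the trisubstituted alkene stay out, and the weakly acidic medium leaves C4 unepimerised.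

Step 15
Reactants: 24 methyl ketone
Product: 25 primary E-allylic alcohol (C1–OH free; C5 silyl ether kept)
Conditions: HF·pyridine, pyridine, THF, 0 °C
Reagents that add atoms: none
Why: Rate‑selective fluoride desilylation: the unhindered primary allylic silyl ether is cleaved far faster by buffered HF·pyridine than the secondary C5 ether flanked by two branched carbons.

Step 16
Reactants: 25 primary E-allylic alcohol
Product: 26 (4R,5S,6S,7R,8S,9R,10R)-9,10-epoxy alcohol
Conditions: Ti(Oi-Pr)4, D-(−)-diethyl tartrate, t-BuOOH, 4 Å MS, CH2Cl2, −20 °C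
Reagents that add atoms: tert-butyl hydroperoxide CC(C)(C)OO
Why: Sharpless asymmetric epoxidation, which addresses only the alkene that carries the allylic hydroxyl; D‑(−)‑tartrate delivers oxygen to the face that gives the (9R,10R)-epoxide, and the E‑geometry fixes C8 and C1 trans on the oxirane.

Step 17
Reactants: 26 epoxy alcohol
Product: 28 (9R,10S)-glycidic acid, via epoxy aldehyde 27 (not isolated)
Conditions: TEMPO (cat.), PhI(OAc)2, MeCN/pH 7 buffer, 0→23 °C
Reagents that add atoms: water O
Why: TEMPO/PhI(OAc)2 oxidation of the primary epoxy alcohol through the aldehyde hydrate to the glycidic acid, under buffered conditions that leave the epoxide, the ketone, the ester and the α‑methylene lactone alone.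

Step 18
Reactants: 28 glycidic acid
Product: 29 pentafluorophenyl (9R,10S)-glycidate
Conditions: C6F5OH, EDC·HCl, CH2Cl2, 0 °C
Reagents that add atoms: pentafluorophenol Oc1c(F)c(F)c(F)c(F)c1F
Why: Carbodiimide esterification with an acidic phenol gives a chromatographically stable, non‑enolisable active ester without added base, so that the epoxide and C4 remain intact.

Step 19
Reactants: 29 pentafluorophenyl glycidate
Product: 31 5-O-tert-butyldimethylsilyl ether of the target (4R,5S,6S,7R,8S,9R,10R), via macrocyclic epoxy diketone 30 (not isolated)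
Conditions: 29 added by syringe pump (12 h) to MgBr2·OEt2 (5 equiv), i-Pr2NEt (8 equiv), CH2Cl2, 23 °C, final 1 mM; then 40 °C; pH 7 buffer
Reagents that add atoms: none
Why: Proposed new method: MgBr2/i‑Pr2NEt soft‑enolises the only enolisable ketone of 29 at its methyl group, the magnesium enolate carbon C2 attacks the non‑enolisable pentafluorophenyl glycidate carbonyl C1 with loss of pentafluorophenoxide to give the ten‑membered 1,3‑diketone 30, and the enolate oxygen on C3 of 30 then opens the adjacent epoxide at C10, which releases the C9 alkoxide and leaves the 3(2H)-furanone. The closest known reactions are the intermolecular soft‑enolisation C‑acylation of ketones with pentafluorophenyl esters or N‑acylbenzotriazoles to 1,3‑diketones and the O‑alkylative closure of 1,3‑diketones that carry an α'‑leaving group (bromide, sulfonium) to 3(2H)-furanones, neither of which has been run as a macrocyclisation or with an epoxide as the leaving group. The carbocycle closes in a 10‑(enolendo)‑exo‑trig acylation and the furanone in a transannular 5‑exo‑tet epoxide opening, for which Mg2+ chelated between the C1 carbonyl and the epoxide oxygen holds the C10–O bond antiperiplanar to the incoming oxygen. C10 is the only stereocentre that changes: it is inverted in the SN2 opening, so its configuration follows from the Sharpless epoxide of step 16, while C9 keeps its C–O bond and its configuration. The step needs C‑ over O‑acylation (magnesium chelate, and only C‑acylation gives the stabilised diketonate), methyl over methine enolisation (C4 is branched), attack at C10 rather than C9 (5‑exo against 6‑endo geometry, C9 further deactivated by the neighbouring acyloxy group) and ring closure over oligomerisation (syringe‑pump dilution, with the trans‑epoxide and the trans‑lactone as turn elements). The lactone, the isovalerate and the silyl ether have no proton that this weak base removes, and the α‑methylene lactone meets no nucleophilic base.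

Step 20
Reactants: 31 5-O-silyl ether of the target
Product: 32 CNP0484215.1 (4R,5S,6S,7S,8S,9R,10R)
Conditions: HF·pyridine, THF, 0→23 °C
Reagents that add atoms: none
Why: Fluoride‑mediated cleavage of the remaining secondary silyl ether under weakly acidic conditions, which promote neither acyl migration between O8 and O9, nor β‑elimination at C5, nor addition to the α‑methylene lactone.

## Compound list

1 | (R)-2,2-dimethyl-1,3-dioxolane-4-carbaldehyde | O=C[C@H]1COC(C)(C)O1 | starting material
2 | (1S,2S)-1-[(4R)-2,2-dimethyl-1,3-dioxolan-4-yl]-2-methylbut-3-en-1-ol | C=C[C@H](C)[C@H](O)[C@H]1COC(C)(C)O1 | intermediate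
3 | TBS ether of 2 | C=C[C@H](C)[C@H](O[Si](C)(C)C(C)(C)C)[C@H]1COC(C)(C)O1 | intermediate
4 | (2R,3S,4S)-3-(tert-butyldimethylsilyloxy)-4-methylhex-5-ene-1,2-diol | C=C[C@H](C)[C@H](O[Si](C)(C)C(C)(C)C)[C@H](O)CO | intermediate
5 | (2S,3S)-2-(tert-butyldimethylsilyloxy)-3-methylpent-4-enal | C=C[C@H](C)[C@H](O[Si](C)(C)C(C)(C)C)C=O | intermediate
6 | 3-bromobut-3-en-1-ol | C=C(Br)CCO | starting material
7 | 3-bromobut-3-enal | C=C(Br)CC=O | intermediate
8 | 3-bromobut-3-enoic acid | C=C(Br)CC(=O)O | intermediate
9 | (S)-4-benzyloxazolidin-2-one | O=C1N[C@@H](Cc2ccccc2)CO1 | starting material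
10 | 3-bromobut-3-enoic pivalic anhydride | C=C(Br)CC(=O)OC(=O)C(C)(C)C | intermediate
11 | (S)-4-benzyl-3-(3-bromobut-3-enoyl)oxazolidin-2-one | C=C(Br)CC(=O)N1[C@@H](Cc2ccccc2)COC1=O | intermediate
12 | (Z)-dibutylboron dienolate of 11 | C=C(Br)/C=C(\OB(CCCC)CCCC)N1[C@@H](Cc2ccccc2)COC1=O | intermediate
13 | Evans syn aldol adduct (2S,3S,4S,5S in the acyl chain) | C=C[C@H](C)[C@H](O[Si](C)(C)C(C)(C)C)[C@@H](O)[C@H](C(Br)=C)C(=O)N1[C@@H](Cc2ccccc2)COC1=O | intermediate
14 | Weinreb amide (2S,3S,4S,5S) | C=C[C@H](C)[C@H](O[Si](C)(C)C(C)(C)C)[C@@H](O)[C@H](C(Br)=C)C(=O)N(C)OC | intermediate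
15 | prop-2-yn-1-ol | C#CCO | starting material
16 | (E)-alkenylalane, dimethylaluminium alkoxide | C[Al](C)/C=C(\C)CO[Al](C)C | intermediate
17 | (E)-3-iodo-2-methylprop-2-en-1-ol | OC/C(C)=C/I | intermediate
18 | (E)-tert-butyl[(3-iodo-2-methylprop-2-en-1-yl)oxy]dimethylsilane | CC(C)(C)[Si](C)(C)OC/C(C)=C/I | intermediate
19 | (E)-[3-(tert-butyldimethylsilyloxy)-2-methylprop-1-en-1-yl]magnesium chloride | CC(C)(C)[Si](C)(C)OC/C(C)=C/[Mg]Cl | intermediate
20 | β-hydroxy enone (2E,5S,6S,7S,8S) | C=C[C@H](C)[C@H](O[Si](C)(C)C(C)(C)C)[C@@H](O)[C@H](C(Br)=C)C(=O)/C=C(\C)CO[Si](C)(C)C(C)(C)C | intermediate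
21 | 1,3-anti diol (2E,4R,5R,6S,7S,8S) | C=C[C@H](C)[C@H](O[Si](C)(C)C(C)(C)C)[C@@H](O)[C@H](C(Br)=C)[C@H](O)/C=C(\C)CO[Si](C)(C)C(C)(C)C | intermediate
22 | trans α-methylene-γ-butyrolactone with free C8–OH | C=C1C(=O)O[C@H]([C@@H](O[Si](C)(C)C(C)(C)C)[C@@H](C)C=C)[C@H]1[C@H](O)/C=C(\C)CO[Si](C)(C)C(C)(C)C | intermediate
23 | C8 isovalerate of 22 | C=C1C(=O)O[C@H]([C@@H](O[Si](C)(C)C(C)(C)C)[C@@H](C)C=C)[C@H]1[C@H](OC(=O)CC(C)C)/C=C(\C)CO[Si](C)(C)C(C)(C)C | intermediate
24 | C3 methyl ketone | C=C1C(=O)O[C@H]([C@@H](O[Si](C)(C)C(C)(C)C)[C@@H](C)C(C)=O)[C@H]1[C@H](OC(=O)CC(C)C)/C=C(\C)CO[Si](C)(C)C(C)(C)C | intermediate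
25 | primary E-allylic alcohol | C=C1C(=O)O[C@H]([C@@H](O[Si](C)(C)C(C)(C)C)[C@@H](C)C(C)=O)[C@H]1[C@H](OC(=O)CC(C)C)/C=C(\C)CO | intermediate
26 | (9R,10R)-epoxy alcohol | C=C1C(=O)O[C@H]([C@@H](O[Si](C)(C)C(C)(C)C)[C@@H](C)C(C)=O)[C@H]1[C@H](OC(=O)CC(C)C)[C@H]2O[C@]2(C)CO | intermediate
27 | epoxy aldehyde | C=C1C(=O)O[C@H]([C@@H](O[Si](C)(C)C(C)(C)C)[C@@H](C)C(C)=O)[C@H]1[C@H](OC(=O)CC(C)C)[C@H]2O[C@]2(C)C=O | intermediate
28 | (9R,10S)-glycidic acid | C=C1C(=O)O[C@H]([C@@H](O[Si](C)(C)C(C)(C)C)[C@@H](C)C(C)=O)[C@H]1[C@H](OC(=O)CC(C)C)[C@H]2O[C@]2(C)C(=O)O | intermediate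
29 | pentafluorophenyl glycidate | C=C1C(=O)O[C@H]([C@@H](O[Si](C)(C)C(C)(C)C)[C@@H](C)C(C)=O)[C@H]1[C@H](OC(=O)CC(C)C)[C@H]2O[C@]2(C)C(=O)Oc3c(F)c(F)c(F)c(F)c3F | intermediate
30 | ten-membered 1,3-diketone with 9,10-epoxide | C=C1C(=O)O[C@@H]2[C@@H](O[Si](C)(C)C(C)(C)C)[C@@H](C)C(=O)CC(=O)[C@@]3(C)O[C@@H]3[C@@H](OC(=O)CC(C)C)[C@@H]12 | intermediate
31 | 5-O-TBS ether of the target | C=C1C(=O)O[C@@H]2[C@@H](O[Si](C)(C)C(C)(C)C)[C@@H](C)C3=CC(=O)[C@](C)(O3)[C@H](O)[C@@H](OC(=O)CC(C)C)[C@@H]12 | intermediate
32 | CNP0484215.1 | C=C1C(=O)O[C@@H]2[C@@H](O)[C@@H](C)C3=CC(=O)[C@](C)(O3)[C@H](O)[C@@H](OC(=O)CC(C)C)[C@@H]12 | target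

## Step count and risks

Total step count: 20. Longest linear sequence: 16 (steps 1–3, 6, 7, 10–20).

**Step 19.**
- What may go wrong:
  - oligomerisation instead of ring closure;
  - opening of the epoxide by bromide or by the neighbouring ester carbonyl before the enolate oxygen arrives;
  - arrest at the chelated magnesium diketonate;
  - migration of the isovaleryl group to the freed C9 alkoxide.
- Fallback: it sets out from 26 and uses known reactions one at a time. Dess–Martin oxidation of 26 gives the epoxy aldehyde 27, which is isolated. A boron‑mediated intramolecular aldol addition (c‑Hex2BCl, Et3N, Et2O, 1 mM, −78→0 °C) follows; the aldehyde is non‑enolisable and more electrophilic than any ester, and this step gives the ten‑membered β‑hydroxy ketone F1. Dess–Martin oxidation of it gives the diketone 30 as an isolated compound. Its 5‑exo epoxide opening by the enol oxygen is then run separately with a catalytic amine base or Cs2CO3. The fallback comes back to the route at 31.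

**Step 12.**
- What may go wrong: capture of the acylpalladium by the C8 hydroxyl, or insertion of the terminal alkene into the alkenyl‑ or acylpalladium bond.
- Fallback: it sets out from 20 and distinguishes the two hydroxyls before the carbonylation. Evans–Tishchenko reduction with acetaldehyde and catalytic SmI2 gives the 1,3‑anti C6 acetate with free C8 hydroxyl F2. TESOTf/2,6‑lutidine gives the C8 triethylsilyl ether F3. K2CO3/MeOH frees only the C6 hydroxyl and gives the mono‑alcohol F4. The carbonylation then has a single hydroxyl to use and gives the C8‑silylated lactone F5. PPTS in MeOH removes the triethylsilyl group, and the fallback comes back to the route at 22.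

**Step 10.**
- What may go wrong: deprotonation at C7 (α to the amide and allylic) by the basic Grignard reagent, with epimerisation or double‑bond migration, or retro‑aldol cleavage of the magnesium alkoxide.
- Fallback: it sets out from 14 and makes the C8–C9 bond without a basic carbanion. TESCl/imidazole gives the C6 triethylsilyl ether amide F6. DIBAL‑H (THF, −78 °C) gives the aldehyde F7. Nozaki–Hiyama–Kishi coupling with 18 (CrCl2, cat. NiCl2, DMF) gives the allylic alcohol F8 as a C8 epimer mixture. Dess–Martin oxidation gives the silylated enone F9. PPTS in MeOH removes the triethylsilyl group, and the fallback comes back to the route at 20.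

## Further compounds

F1 | step 19 | ten-membered β-hydroxy ketone (C1 carbinol, either epimer) | C=C1C(=O)O[C@@H]2[C@@H](O[Si](C)(C)C(C)(C)C)[C@@H](C)C(=O)CC(O)[C@@]3(C)O[C@@H]3[C@@H](OC(=O)CC(C)C)[C@@H]12
F2 | step 12 | 1,3-anti C6 acetate with free C8 hydroxyl | C=C[C@H](C)[C@H](O[Si](C)(C)C(C)(C)C)[C@@H](OC(C)=O)[C@H](C(Br)=C)[C@H](O)/C=C(\C)CO[Si](C)(C)C(C)(C)C
F3 | step 12 | C8 triethylsilyl ether | C=C[C@H](C)[C@H](O[Si](C)(C)C(C)(C)C)[C@@H](OC(C)=O)[C@H](C(Br)=C)[C@H](O[Si](CC)(CC)CC)/C=C(\C)CO[Si](C)(C)C(C)(C)C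
F4 | step 12 | mono-alcohol (C6–OH free, C8–OTES) | C=C[C@H](C)[C@H](O[Si](C)(C)C(C)(C)C)[C@@H](O)[C@H](C(Br)=C)[C@H](O[Si](CC)(CC)CC)/C=C(\C)CO[Si](C)(C)C(C)(C)C
F5 | step 12 | C8-silylated lactone | C=C1C(=O)O[C@H]([C@@H](O[Si](C)(C)C(C)(C)C)[C@@H](C)C=C)[C@H]1[C@H](O[Si](CC)(CC)CC)/C=C(\C)CO[Si](C)(C)C(C)(C)C
F6 | step 10 | C6 triethylsilyl ether amide | C=C[C@H](C)[C@H](O[Si](C)(C)C(C)(C)C)[C@@H](O[Si](CC)(CC)CC)[C@H](C(Br)=C)C(=O)N(C)OC
F7 | step 10 | aldehyde | C=C[C@H](C)[C@H](O[Si](C)(C)C(C)(C)C)[C@@H](O[Si](CC)(CC)CC)[C@H](C(Br)=C)C=O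
F8 | step 10 | allylic alcohol (C8 epimer mixture) | C=C[C@H](C)[C@H](O[Si](C)(C)C(C)(C)C)[C@@H](O[Si](CC)(CC)CC)[C@H](C(Br)=C)C(O)/C=C(\C)CO[Si](C)(C)C(C)(C)C
F9 | step 10 | silylated enone | C=C[C@H](C)[C@H](O[Si](C)(C)C(C)(C)C)[C@@H](O[Si](CC)(CC)CC)[C@H](C(Br)=C)C(=O)/C=C(\C)CO[Si](C)(C)C(C)(C)C
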